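**Retrosynthetic overview**
1. The target comes from indane alcohol 17 by acetylation; 17 comes from hydrazone 14 by the key ring closure, which makes the benzylic CH2–CMe2 bond of the cyclopentane last: an iron-hydride HAT radical cyclisation of a 2-methylallyl arm onto the neighbouring aldehyde N-tosylhydrazone, which then sheds sulfinate and N2 so that the aldehyde carbon ends as the ring CH2.
2. Enabling feature: the two benzylic CH2 carbons of the five-membered ring sit on adjacent benzene carbons (ring-fusion atoms C3a/C7a), and the quaternary C2 carries two identical methyls. A 2-methylallyl group is therefore a latent tertiary radical that reaches the hydrazone carbon in a 5-exo closure, and no stereocentre has to be set.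
3. The two ester arms are told apart by a temporary ring: the aldehyde carbon and the adjacent CH2OH are locked as a 1-methoxy-1,3-dihydro-2-benzofuran (step 6), the remote CH2OH takes the butanoate (step 7), and tosylhydrazide reopens the ring (step 9).
4. The pentasubstituted benzene comes from dimethyl 2-methylisophthalate: chloroethyl arm by toluate-anion hydroxymethylation and lactone opening, bromination at the one electronically favoured position, then magnesiation/formylation at either of two equivalent C–H positions of the C2v-symmetric diester 6 (desymmetrisation); the bromide becomes 2-methylallyl by Stille coupling.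
5. Ring order: benzene ring purchased; temporary isochromanone ring (formed step 1, opened step 3); temporary dihydro-2-benzofuran ring (formed step 6, opened step 9); cyclopentane ring last (step 10).

Key step: step 10

Remark: the target is achiral; compounds 11–13 and 15–16 each carry one stereocentre that is destroyed later and are used as racemates; dimethyl 2-methylisophthalate is taken as a catalogue compound.

**Route**

Step 1
Reactants: 1 dimethyl 2-methylbenzene-1,3-dicarboxylate
Product: 3 methyl 1-oxo-3,4-dihydro-1H-2-benzopyran-5-carboxylate, via hydroxyethyl diester lithium alkoxide 2 (not isolated)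
Conditions: LiN(iPr)2 (1.1 equiv), THF, −78 °C; CH2O gas (from cracked paraformaldehyde), −78 °C → rt; aqueous work-up
Reagents that add atoms: formaldehyde (C=O)
Why: Lateral (benzylic) lithiation of the ortho-toluate gives a dienolate that should add to formaldehyde, and the alkoxide then lactonises onto one of the two equivalent flanking esters (toluate-anion route to 3,4-dihydroisocoumarins).

Step 2
Reactants: 3 methyl 1-oxo-3,4-dihydro-1H-2-benzopyran-5-carboxylate
Product: 4 methyl 7-bromo-1-oxo-3,4-dihydro-1H-2-benzopyran-5-carboxylate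
Conditions: N-bromosuccinimide (1.1 equiv), conc. H2SO4, rt; pour on ice
Reagents that add atoms: N-bromosuccinimide (O=C1CCC(=O)N1Br)
Why: Electrophilic aromatic bromination of a deactivated arene in sulfuric acid should go only to C7, the one position that is meta to both carbonyl groups and para to the alkyl arm.

Step 3
Reactants: 4 methyl 7-bromo-1-oxo-3,4-dihydro-1H-2-benzopyran-5-carboxylate
Product: 6 dimethyl 5-bromo-2-(2-chloroethyl)benzene-1,3-dicarboxylate, via chloroethyl aroyl chloride 5 (not isolated)
Conditions: SOCl2 (4 equiv), ZnCl2 (5 mol%), 80 °C; concentrate; MeOH, 0 °C → rt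
Reagents that add atoms: thionyl chloride (O=S(Cl)Cl); methanol (CO)
Why: ZnCl2-assisted alkyl–oxygen cleavage of the lactone by chloride with conversion of the carboxyl group to the acid chloride (the usual lactone to ω-chloroacyl chloride opening) installs the chloroethyl arm, and methanolysis should give the C2v-symmetric diester.

Step 4
Reactants: 6 dimethyl 5-bromo-2-(2-chloroethyl)benzene-1,3-dicarboxylate
Product: 8 dimethyl 5-bromo-2-(2-chloroethyl)-4-formylbenzene-1,3-dicarboxylate, via arylmagnesium chloride 7 (not isolated)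
Conditions: TMPMgCl·LiCl (1.2 equiv), THF, −20 °C; DMF (2 equiv), −20 °C → rt; aqueous work-up
Reagents that add atoms: N,N-dimethylformamide (CN(C)C=O)
Why: Directed ortho-magnesiation with the hindered mixed Mg/Li amide at the ring C–H flanked by bromine and an ester, followed by formylation with DMF, should give one aldehyde because the two such positions are equivalent; this step breaks the symmetry.

Step 5
Reactants: 8 dimethyl 5-bromo-2-(2-chloroethyl)-4-formylbenzene-1,3-dicarboxylate
Product: 9 dimethyl 5-bromo-2-(2-chloroethyl)-4-(dimethoxymethyl)benzene-1,3-dicarboxylate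
Conditions: HC(OMe)3 (3 equiv), TsOH·H2O (5 mol%), MeOH, 50 °C
Reagents that add atoms: trimethyl orthoformate (COC(OC)OC)
Why: Acid-catalysed acetalisation with orthoformate masks the aldehyde so that it keeps its oxidation level through the ester reduction.

Step 6
Reactants: 9 dimethyl 5-bromo-2-(2-chloroethyl)-4-(dimethoxymethyl)benzene-1,3-dicarboxylate
Product: 11 [7-bromo-4-(2-chloroethyl)-1-methoxy-1,3-dihydro-2-benzofuran-5-yl]methanol (racemic), via diol dimethyl acetal 10 (not isolated)
Conditions: iBu2AlH (5 equiv), CH2Cl2, −78 → 0 °C; aq. KNaC4H4O6 (Rochelle salt) work-up; then PPTS (10 mol%), CH2Cl2, rt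
Reagents that add atoms: none
Why: Hydride reduction of both esters followed by acid-catalysed intramolecular transacetalisation, in which only the CH2OH ortho to the acetal carbon can close a five-membered ring, should make the two hydroxymethyl groups chemically different; the acetal stereocentre forms as a racemate and is destroyed in step 9.

Step 7
Reactants: 11 [7-bromo-4-(2-chloroethyl)-1-methoxy-1,3-dihydro-2-benzofuran-5-yl]methanol
Product: 12 [7-bromo-4-(2-chloroethyl)-1-methoxy-1,3-dihydro-2-benzofuran-5-yl]methyl butanoate (racemic)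
Conditions: (PrCO)2O (1.3 equiv), Et3N (2 equiv), DMAP (5 mol%), CH2Cl2, 0 °C → rt
Reagents that add atoms: butanoic anhydride (CCCC(=O)OC(=O)CCC)
Why: DMAP-catalysed acylation of the only free hydroxyl should be clean because the mixed cyclic acetal is stable to base.

Step 8
Reactants: 12 [7-bromo-4-(2-chloroethyl)-1-methoxy-1,3-dihydro-2-benzofuran-5-yl]methyl butanoate
Product: 13 [4-(2-chloroethyl)-1-methoxy-7-(2-methylprop-2-en-1-yl)-1,3-dihydro-2-benzofuran-5-yl]methyl butanoate (racemic)
Conditions: tributyl(2-methylprop-2-en-1-yl)stannane (1.3 equiv), Pd(PPh3)4 (5 mol%), toluene, 100 °C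
Reagents that add atoms: tributyl(2-methylprop-2-en-1-yl)stannane (CCCC[Sn](CCCC)(CCCC)CC(C)=C)
Why: Stille allyl–aryl coupling under neutral conditions should spare ester, acetal and primary alkyl chloride, and the 2-methylallyl unit is symmetric so α- and γ-transfer give the same product.

Step 9
Reactants: 13 [4-(2-chloroethyl)-1-methoxy-7-(2-methylprop-2-en-1-yl)-1,3-dihydro-2-benzofuran-5-yl]methyl butanoate
Product: 14 {2-(2-chloroethyl)-3-(hydroxymethyl)-5-(2-methylprop-2-en-1-yl)-4-[(E)-{2-[(4-methylphenyl)sulfonyl]hydrazinylidene}methyl]phenyl}methyl butanoate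
Conditions: TsNHNH2 (1.1 equiv), PPTS (10 mol%), THF, 40 °C
Reagents that add atoms: 4-methylbenzenesulfonohydrazide (Cc1ccc(cc1)S(=O)(=O)NN)
Why: Acid-catalysed exchange of the cyclic acetal for the conjugated N-sulfonylhydrazone (E isomer for steric reasons) should open the temporary ring and free the second hydroxymethyl group without touching the butanoate.

Step 10
Reactants: 14 {2-(2-chloroethyl)-3-(hydroxymethyl)-5-(2-methylprop-2-en-1-yl)-4-[(E)-{2-[(4-methylphenyl)sulfonyl]hydrazinylidene}methyl]phenyl}methyl butanoate
Product: 17 [5-(2-chloroethyl)-4-(hydroxymethyl)-2,2-dimethyl-2,3-dihydro-1H-inden-6-yl]methyl butanoate, via cyclised sulfonylhydrazide 15 (not isolated), via alkyl diazene 16 (not isolated)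
Conditions: Fe(acac)3 (30 mol%), PhSiH3 (2.5 equiv), EtOH/THF, argon, 60 °C; then NaOAc (2 equiv), 75 °C
Reagents that add atoms: none
Why: An iron hydride formed from Fe(acac)3 and PhSiH3 should transfer a hydrogen atom to the terminal CH2 of the 1,1-disubstituted alkene (Markovnikov sense) to give the tertiary radical ArCH2C•Me2. This nucleophilic radical adds to the carbon of the ortho C=N bond in a 5-exo-trig closure that forms the benzylic CH2–quaternary carbon bond and the cyclopentane ring; reduction and protonation of the hydrazinyl radical give N-alkyl-N'-tosylhydrazine 15, which on warming with acetate loses sulfinate to diazene 16, and this expels N2 to leave the ring CH2. The closest known reaction types are the iron/silane HAT-initiated reductive coupling of alkenes with sulfonylhydrazones (olefin hydromethylation and the related alkene–hydrazone cyclisations) and the Caglioti-type collapse of alkyl tosylhydrazines to alkanes. The product has no stereocentre, and the C–N stereocentre of 15 is transient. The step needs radical formation at the methyl-bearing carbon, C- rather than N-attack on the hydrazone, and tolerance of the alkyl chloride, ester and free alcohol; these are secured by the 1,1-disubstitution of the alkene, the ortho relationship of the two arms, the polarity match between a nucleophilic tertiary radical and the electrophilic hydrazone carbon, and the neutral radical conditions.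

Step 11
Reactants: 17 [5-(2-chloroethyl)-4-(hydroxymethyl)-2,2-dimethyl-2,3-dihydro-1H-inden-6-yl]methyl butanoate
Product: 18 [4-(acetyloxymethyl)-5-(2-chloroethyl)-2,2-dimethyl-2,3-dihydro-1H-inden-6-yl]methyl butanoate (target)
Conditions: Ac2O (1.5 equiv), pyridine, DMAP (5 mol%), CH2Cl2, 0 °C → rt
Reagents that add atoms: acetic anhydride (CC(=O)OC(C)=O)
Why: Standard DMAP-catalysed acetylation of the remaining primary benzylic alcohol should complete the two different esters.

**Compound list**
1 | dimethyl 2-methylbenzene-1,3-dicarboxylate | COC(=O)c1cccc(C(=O)OC)c1C | starting material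
2 | dimethyl 2-(2-hydroxyethyl)benzene-1,3-dicarboxylate, lithium alkoxide | [Li+].[O-]CCc1c(C(=O)OC)cccc1C(=O)OC | intermediate (not isolated)
3 | methyl 1-oxo-3,4-dihydro-1H-2-benzopyran-5-carboxylate | COC(=O)c1cccc2c1CCOC2=O | intermediate
4 | methyl 7-bromo-1-oxo-3,4-dihydro-1H-2-benzopyran-5-carboxylate | COC(=O)c1cc(Br)cc2c1CCOC2=O | intermediate
5 | methyl 5-bromo-3-(chlorocarbonyl)-2-(2-chloroethyl)benzoate | COC(=O)c1cc(Br)cc(C(Cl)=O)c1CCCl | intermediate (not isolated)
6 | dimethyl 5-bromo-2-(2-chloroethyl)benzene-1,3-dicarboxylate | COC(=O)c1cc(Br)cc(C(=O)OC)c1CCCl | intermediate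
7 | [6-bromo-3-(2-chloroethyl)-2,4-bis(methoxycarbonyl)phenyl]magnesium chloride | COC(=O)c1cc(Br)c([Mg]Cl)c(C(=O)OC)c1CCCl | intermediate (not isolated)
8 | dimethyl 5-bromo-2-(2-chloroethyl)-4-formylbenzene-1,3-dicarboxylate | COC(=O)c1cc(Br)c(C=O)c(C(=O)OC)c1CCCl | intermediate
9 | dimethyl 5-bromo-2-(2-chloroethyl)-4-(dimethoxymethyl)benzene-1,3-dicarboxylate | COC(=O)c1cc(Br)c(C(OC)OC)c(C(=O)OC)c1CCCl | intermediate
10 | [5-bromo-2-(2-chloroethyl)-4-(dimethoxymethyl)benzene-1,3-diyl]dimethanol | OCc1cc(Br)c(C(OC)OC)c(CO)c1CCCl | intermediate (not isolated)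
11 | [7-bromo-4-(2-chloroethyl)-1-methoxy-1,3-dihydro-2-benzofuran-5-yl]methanol (racemic) | COC1OCc2c(CCCl)c(CO)cc(Br)c12 | intermediate
12 | [7-bromo-4-(2-chloroethyl)-1-methoxy-1,3-dihydro-2-benzofuran-5-yl]methyl butanoate (racemic) | CCCC(=O)OCc1cc(Br)c2c(c1CCCl)COC2OC | intermediate
13 | [4-(2-chloroethyl)-1-methoxy-7-(2-methylprop-2-en-1-yl)-1,3-dihydro-2-benzofuran-5-yl]methyl butanoate (racemic) | CCCC(=O)OCc1cc(CC(C)=C)c2c(c1CCCl)COC2OC | intermediate
14 | {2-(2-chloroethyl)-3-(hydroxymethyl)-5-(2-methylprop-2-en-1-yl)-4-[(E)-{2-[(4-methylphenyl)sulfonyl]hydrazinylidene}methyl]phenyl}methyl butanoate | CCCC(=O)OCc1cc(CC(C)=C)c(/C=N/NS(=O)(=O)c2ccc(C)cc2)c(CO)c1CCCl | intermediate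
15 | [5-(2-chloroethyl)-4-(hydroxymethyl)-2,2-dimethyl-3-{2-[(4-methylphenyl)sulfonyl]hydrazinyl}-2,3-dihydro-1H-inden-6-yl]methyl butanoate (racemic) | CCCC(=O)OCc1cc2c(c(CO)c1CCCl)C(NNS(=O)(=O)c3ccc(C)cc3)C(C)(C)C2 | intermediate (not isolated)
16 | [5-(2-chloroethyl)-3-diazenyl-4-(hydroxymethyl)-2,2-dimethyl-2,3-dihydro-1H-inden-6-yl]methyl butanoate (racemic) | CCCC(=O)OCc1cc2c(c(CO)c1CCCl)C(N=N)C(C)(C)C2 | intermediate (not isolated)
17 | [5-(2-chloroethyl)-4-(hydroxymethyl)-2,2-dimethyl-2,3-dihydro-1H-inden-6-yl]methyl butanoate | CCCC(=O)OCc1cc2c(c(CO)c1CCCl)CC(C)(C)C2 | intermediate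
18 | [4-(acetyloxymethyl)-5-(2-chloroethyl)-2,2-dimethyl-2,3-dihydro-1H-inden-6-yl]methyl butanoate | CCCC(=O)OCc1cc2c(c(COC(C)=O)c1CCCl)CC(C)(C)C2 | target

**Step count**
Total steps: 11. Longest linear sequence: 11 steps (the route is fully linear).

**Three steps most likely to fail**

Step 4 (magnesiation/formylation). The amide base may instead remove a benzylic proton of the chloroethyl arm, which sits between the two esters, with loss of chloride to a styrene; the ortho-bromo arylmagnesium may also eliminate to an aryne. Fallback, from 6 back to 13, avoiding strong base: Miyaura borylation of 6 (Pd(dppf)Cl2, B2pin2, KOAc, dioxane, 80 °C) should give the pinacol boronate F1, oxidised with Oxone (2KHSO5·KHSO4·K2SO4) in acetone/water to the phenol F2. Duff formylation under acidic conditions (hexamethylenetetramine, CF3CO2H, 80 °C, then aqueous acid) at either of the two equivalent ortho positions should give the salicylaldehyde F3, and Tf2O/pyridine the aryl triflate F4. F4 is then taken through the chemistry of steps 5 to 7 in place of the bromide: the dimethyl acetal F5, the diol F6, the cyclic acetal alcohol F7 and the butanoate F8. Stille coupling of F8 with the same stannane (Pd(PPh3)4, LiCl, dioxane, 100 °C) rejoins the route at 13.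

Step 10 (key ring closure). The tertiary radical may be reduced to an isobutyl group before it cyclises; the hydroxy hydrazone may sit as its ring tautomer and hide the C=N acceptor; the free hydroxymethyl group may alkylate intramolecularly at the chloroethyl arm on heating; or loss of sulfinate and N2 may stall. Fallback, from 13 back to 17, in two separate known operations: AcOH/H2O/THF hydrolysis of the acetal should give the lactol F9 (in equilibrium with its hydroxy aldehyde). The Fe(acac)3/PhSiH3 HAT-initiated alkene–carbonyl radical cyclisation in EtOH at 60 °C should then close the same bond to the indan-1-ol F10. Ionic hydrogenation of the secondary benzylic carbinol (Et3SiH, BF3·OEt2, CH2Cl2, −40 °C), which ionises far more readily than the primary benzylic positions, returns to 17.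

Step 8 (Stille coupling). The double bond may migrate into conjugation with the arene under palladium hydride catalysis, giving the useless 2-methylprop-1-enyl isomer, or oxidative addition at the ortho-substituted bromide may be slow, leading to protodebromination. Fallback, from 12 back to 13, building the alkene by carbonyl chemistry: Pd-catalysed mono-α-arylation of acetone ([Pd(cinnamyl)Cl]2, Mor-DalPhos, Cs2CO3, acetone, 90 °C) should give the arylacetone F11, and Wittig methylenation (Ph3PCH3Br, KOtBu, THF, 0 °C) gives 13.

**Further compounds**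
F1 | step 4 | dimethyl 2-(2-chloroethyl)-5-(4,4,5,5-tetramethyl-1,3,2-dioxaborolan-2-yl)benzene-1,3-dicarboxylate | COC(=O)c1cc(B2OC(C)(C)C(C)(C)O2)cc(C(=O)OC)c1CCCl
F2 | step 4 | dimethyl 2-(2-chloroethyl)-5-hydroxybenzene-1,3-dicarboxylate | COC(=O)c1cc(O)cc(C(=O)OC)c1CCCl
F3 | step 4 | dimethyl 2-(2-chloroethyl)-4-formyl-5-hydroxybenzene-1,3-dicarboxylate | COC(=O)c1cc(O)c(C=O)c(C(=O)OC)c1CCCl
F4 | step 4 | dimethyl 2-(2-chloroethyl)-4-formyl-5-[(trifluoromethanesulfonyl)oxy]benzene-1,3-dicarboxylate | COC(=O)c1cc(OS(=O)(=O)C(F)(F)F)c(C=O)c(C(=O)OC)c1CCCl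
F5 | step 4 | dimethyl 2-(2-chloroethyl)-4-(dimethoxymethyl)-5-[(trifluoromethanesulfonyl)oxy]benzene-1,3-dicarboxylate | COC(=O)c1cc(OS(=O)(=O)C(F)(F)F)c(C(OC)OC)c(C(=O)OC)c1CCCl
F6 | step 4 | 4-(2-chloroethyl)-2-(dimethoxymethyl)-3,5-bis(hydroxymethyl)phenyl trifluoromethanesulfonate | OCc1cc(OS(=O)(=O)C(F)(F)F)c(C(OC)OC)c(CO)c1CCCl
F7 | step 4 | 4-(2-chloroethyl)-5-(hydroxymethyl)-1-methoxy-1,3-dihydro-2-benzofuran-7-yl trifluoromethanesulfonate (racemic) | COC1OCc2c(CCCl)c(CO)cc(OS(=O)(=O)C(F)(F)F)c12
F8 | step 4 | {4-(2-chloroethyl)-1-methoxy-7-[(trifluoromethanesulfonyl)oxy]-1,3-dihydro-2-benzofuran-5-yl}methyl butanoate (racemic) | CCCC(=O)OCc1cc(OS(=O)(=O)C(F)(F)F)c2c(c1CCCl)COC2OC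
F9 | step 10 | [4-(2-chloroethyl)-1-hydroxy-7-(2-methylprop-2-en-1-yl)-1,3-dihydro-2-benzofuran-5-yl]methyl butanoate (racemic lactol) | CCCC(=O)OCc1cc(CC(C)=C)c2c(c1CCCl)COC2O
F10 | step 10 | [5-(2-chloroethyl)-3-hydroxy-4-(hydroxymethyl)-2,2-dimethyl-2,3-dihydro-1H-inden-6-yl]methyl butanoate (racemic) | CCCC(=O)OCc1cc2c(c(CO)c1CCCl)C(O)C(C)(C)C2
F11 | step 8 | [4-(2-chloroethyl)-1-methoxy-7-(2-oxopropyl)-1,3-dihydro-2-benzofuran-5-yl]methyl butanoate (racemic) | CCCC(=O)OCc1cc(CC(C)=O)c2c(c1CCCl)COC2OC
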